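**Plan**

- Retrosynthesis: the two ring–diene bonds are cut first, as a twofold Suzuki–Miyaura coupling of one cyclohexenyl boronate (used twice, because of the twofold axis) with (1E,3E)-1,4-diiodobuta-1,3-diene. In the ring, the C5–C6 and C2=C3 bonds are then cut.
- Enabling feature (ring atoms: C1 quaternary carbon, C2 olefinic CH, C3 olefinic carbon carrying the diene, C4 and C5 CH2, C6 carbinol): C1 carries two one-carbon arms, C6 and C2, and C3–C4–C5 is an unbranched three-carbon unit functionalised only at C3. The cyclohex-3-en-1-ol ring is therefore the [3+3] union of an α-vinyl aldehyde (C6, C1, C2) with a 3-boryl-but-3-enyl nucleophile (C5, C4, C3).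
- Forward order: geraniol gives the acyclic C1 stereocentre, then the side-chain oxirane, then the α-vinyl aldehyde. A one-flask catalytic asymmetric alkylzinc addition (C5–C6) and ring-closing metathesis (C2=C3) closes the ring with boron on C3. The tetraene is made last.
- Stereochemistry: C1 comes from a Sharpless epoxidation relayed by a stereospecific anti 1,2-shift; the oxirane from a Shi epoxidation; C6 from a chiral amino-alcohol catalyst; the E,E-diene from the diiodide.

Key step: step 10

Remark: geraniol, 3-bromobut-3-en-1-ol, acetylene, (+)-MIB [(2R)-3-exo-morpholinoisoborneol] and the D-fructose-derived Shi ketone are taken to be commercial; the ring numbering of the plan is used throughout.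

**Step 1**
Reactants: 1 geraniol [(2E)-3,7-dimethylocta-2,6-dien-1-ol]
Product: 2 [(2R,3R)-3-methyl-3-(4-methylpent-3-en-1-yl)oxiran-2-yl]methanol
Conditions: t-BuOOH, Ti(OiPr)4 (5 mol%), D-(−)-diisopropyl tartrate (6 mol%), 4 Å MS, CH2Cl2, −20 °C
Reagents that add atoms: tert-butyl hydroperoxide, CC(C)(C)OO
Why: Sharpless asymmetric epoxidation, in which the titanium tartrate complex binds the allylic hydroxyl and, with the D-(−)-tartrate, delivers oxygen to the face of the 2,3-olefin that gives the (2R,3R)-epoxide, while the 6,7-olefin has no directing hydroxyl and is left alone.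

**Step 2**
Reactants: 2 [(2R,3R)-3-methyl-3-(4-methylpent-3-en-1-yl)oxiran-2-yl]methanol
Product: 3 tert-butyldimethylsilyl ether of 2
Conditions: TBSCl, imidazole, DMF, rt
Reagents that add atoms: tert-butyldimethylsilyl chloride, CC(C)(C)[Si](C)(C)Cl
Why: Routine silylation of the primary alcohol, which turns the carbinol carbon into the siloxymethyl group that is to migrate in step 3.

**Step 3**
Reactants: 3 tert-butyldimethylsilyl ether of 2
Product: 4 (2R)-2-{[tert-butyl(dimethyl)silyl]oxymethyl}-2,6-dimethylhept-5-enal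
Conditions: MeAl(OAr)2 (Ar = 4-bromo-2,6-di-tert-butylphenyl, 2 equiv), CH2Cl2, −78 °C; aq. NaHCO3
Reagents that add atoms: none
Why: Lewis-acid-promoted rearrangement of a 2,3-epoxy silyl ether (semipinacol type), in which the bulky aluminium phenoxide ionises the tertiary C–O bond and the siloxymethyl group shifts anti to the departing oxygen, so that the epoxide configuration is relayed with inversion into the (R)-quaternary carbon (the future C1) and the former epoxide CH becomes the aldehyde.

**Step 4**
Reactants: 4 (2R)-2-{[tert-butyl(dimethyl)silyl]oxymethyl}-2,6-dimethylhept-5-enal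
Product: 5 tert-butyl{[(2S)-2-ethenyl-2,6-dimethylhept-5-en-1-yl]oxy}dimethylsilane
Conditions: Ph3PCH3Br, KOtBu, THF, 0 °C to rt
Reagents that add atoms: methyltriphenylphosphonium bromide, C[P+](c1ccccc1)(c1ccccc1)c1ccccc1.[Br-]
Why: Wittig methylenation of a hindered, non-enolisable aldehyde, whose quaternary centre has no α-hydrogen and cannot epimerise; the new vinyl CH is the future C2.

**Step 5**
Reactants: 5 tert-butyl{[(2S)-2-ethenyl-2,6-dimethylhept-5-en-1-yl]oxy}dimethylsilane
Product: 6 tert-butyl({(2S)-2-[2-((2R)-3,3-dimethyloxiran-2-yl)ethyl]-2-methylbut-3-en-1-yl}oxy)dimethylsilane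
Conditions: D-fructose-derived Shi ketone (30 mol%), Oxone (KHSO5), K2CO3, Bu4NHSO4, MeCN/dimethoxymethane/aq. Na2B4O7 buffer, 0 °C
Reagents that add atoms: potassium peroxymonosulfate, [K+].[O-]S(=O)(=O)OO
Why: Shi epoxidation, in which the chiral dioxirane attacks the electron-rich trisubstituted olefin through the spiro transition state on the face that gives the (R)-oxirane, while the hindered monosubstituted vinyl group reacts far more slowly.

**Step 6**
Reactants: 6 tert-butyl({(2S)-2-[2-((2R)-3,3-dimethyloxiran-2-yl)ethyl]-2-methylbut-3-en-1-yl}oxy)dimethylsilane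
Product: 7 (2S)-2-[2-((2R)-3,3-dimethyloxiran-2-yl)ethyl]-2-methylbut-3-en-1-ol
Conditions: Bu4NF, THF, 0 °C
Reagents that add atoms: none
Why: Fluoride-mediated desilylation under non-acidic conditions, which the trisubstituted oxirane should survive.

**Step 7**
Reactants: 7 (2S)-2-[2-((2R)-3,3-dimethyloxiran-2-yl)ethyl]-2-methylbut-3-en-1-ol
Product: 8 (2S)-2-[2-((2R)-3,3-dimethyloxiran-2-yl)ethyl]-2-methylbut-3-enal
Conditions: nPr4N[RuO4] (5 mol%), N-methylmorpholine N-oxide, 4 Å MS, CH2Cl2, rt
Reagents that add atoms: none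
Why: Ley–Griffith oxidation of the neopentyl-type primary alcohol under neutral conditions gives the α-quaternary aldehyde (the future C6), which can neither epimerise nor move its double bond into conjugation.

**Step 8**
Reactants: 9 3-bromobut-3-en-1-ol
Product: 10 3-(4,4,5,5-tetramethyl-1,3,2-dioxaborolan-2-yl)but-3-en-1-ol
Conditions: B2pin2, PdCl2(PPh3)2 (3 mol%), PPh3, KOPh, toluene, 50 °C
Reagents that add atoms: bis(pinacolato)diboron, CC1(C)OB(OC1(C)C)B1OC(C)(C)C(C)(C)O1
Why: Miyaura borylation of the alkenyl bromide (oxidative addition to zerovalent palladium, transmetalation from the phenoxide-activated diboron, reductive elimination), which tolerates the free hydroxyl.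

**Step 9**
Reactants: 10 3-(4,4,5,5-tetramethyl-1,3,2-dioxaborolan-2-yl)but-3-en-1-ol
Product: 11 2-(4-iodobut-1-en-2-yl)-4,4,5,5-tetramethyl-1,3,2-dioxaborolane
Conditions: I2, PPh3, imidazole, CH2Cl2, 0 °C
Reagents that add atoms: iodine, II
Why: Appel-type iodination of the primary alcohol through the alkoxyphosphonium salt, to which the vinyl boronate is inert.

**Step 10**
Reactants: 8 (2S)-2-[2-((2R)-3,3-dimethyloxiran-2-yl)ethyl]-2-methylbut-3-enal; 11 2-(4-iodobut-1-en-2-yl)-4,4,5,5-tetramethyl-1,3,2-dioxaborolane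
Product: 14 (1R,2S)-2-[2-((2R)-3,3-dimethyloxiran-2-yl)ethyl]-2-methyl-4-(4,4,5,5-tetramethyl-1,3,2-dioxaborolan-2-yl)cyclohex-3-en-1-ol, via dialkylzinc 12 (not isolated), via octadienol 13 (not isolated)
Conditions: 11, Et2Zn, CuI (cat.), 50 °C, then vacuum; (+)-MIB (5 mol%), 8, toluene, 0 °C to rt; i-PrOH; second-generation Grubbs catalyst (5 mol%), 45 °C, one flask
Reagents that add atoms: none
Why: Iodine–zinc exchange of 11 gives the dialkylzinc 12, whose (+)-MIB zinc complex transfers one primary alkyl group to the Re face of the non-enolisable aldehyde 8 through the bimetallic transition state of amino-alcohol-catalysed dialkylzinc additions, forming C5–C6; the ruthenium alkylidene then loads on the vinyl group at C1 of the zinc alkoxide of 13 and closes onto the 1,1-disubstituted vinyl boronate by [2+2] cycloaddition and cycloreversion, forming C2=C3 and releasing ethylene. The closest known reaction types are the catalytic enantioselective addition of functionalised dialkylzincs to α-branched aldehydes and the ring-closing metathesis of α-substituted vinyl boronates to cyclic alkenyl boronates. The six-membered ring is closed by ring-closing metathesis of the octa-1,7-diene 13, which can give only the endocyclic Z-olefin. The one new stereocentre, C6, is set by the catalyst (the (−)-ligand gives (S)-1-phenylpropanol from benzaldehyde and the priority order at C6 is the same, so the (+)-ligand should give R), while C1, being quaternary, and the oxirane pass through unchanged. The step needs the alkylzinc to choose the aldehyde over the oxirane and the boronate, which the low nucleophilicity of a dialkylzinc in the absence of a strong Lewis acid should secure, and it needs alkyl transfer to stop before metathesis, which the i-PrOH quench of residual C–Zn bonds should secure.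

**Step 11**
Reactants: 15 acetylene (two molecules)
Product: 16 (1E,3E)-1,4-diiodobuta-1,3-diene
Conditions: HC≡CH (1 atm), I2, NaI, Na2PtCl6 (cat.), MeOH, rt
Reagents that add atoms: iodine, II
Why: Platinum-catalysed iodinative dimerisation of acetylene, in which trans-iodoplatination of two acetylene molecules and reductive elimination of the two (E)-2-iodovinyl ligands should give the (1E,3E)-diiodide stereoselectively.

**Step 12**
Reactants: 14 (1R,2S)-2-[2-((2R)-3,3-dimethyloxiran-2-yl)ethyl]-2-methyl-4-(4,4,5,5-tetramethyl-1,3,2-dioxaborolan-2-yl)cyclohex-3-en-1-ol (two molecules); 16 (1E,3E)-1,4-diiodobuta-1,3-diene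
Product: 17 (1R,1'R,2S,2'S)-4,4'-[(1E,3E)-buta-1,3-diene-1,4-diyl]bis{2-[2-((2R)-3,3-dimethyloxiran-2-yl)ethyl]-2-methylcyclohex-3-en-1-ol} (the target)
Conditions: Pd(OAc)2 (5 mol%), SPhos (10 mol%), aq. K3PO4, THF, 40 °C, degassed, dark
Reagents that add atoms: none
Why: Twofold Suzuki–Miyaura coupling with retention of configuration at all four olefinic carbons joins two identical halves at C3 and C3' to the (E,E)-diene, and the mild phosphate base should leave the free carbinols and the oxiranes untouched.

**Compound list**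

1 | geraniol, (2E)-3,7-dimethylocta-2,6-dien-1-ol | CC(C)=CCC/C(C)=C/CO | starting material
2 | [(2R,3R)-3-methyl-3-(4-methylpent-3-en-1-yl)oxiran-2-yl]methanol | OC[C@H]1O[C@]1(C)CCC=C(C)C | intermediate
3 | tert-butyldimethylsilyl ether of 2 | CC(C)(C)[Si](C)(C)OC[C@H]1O[C@]1(C)CCC=C(C)C | intermediate
4 | (2R)-2-{[tert-butyl(dimethyl)silyl]oxymethyl}-2,6-dimethylhept-5-enal | CC(C)(C)[Si](C)(C)OC[C@@](C=O)(C)CCC=C(C)C | intermediate
5 | tert-butyl{[(2S)-2-ethenyl-2,6-dimethylhept-5-en-1-yl]oxy}dimethylsilane | CC(C)(C)[Si](C)(C)OC[C@@](C=C)(C)CCC=C(C)C | intermediate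
6 | tert-butyl({(2S)-2-[2-((2R)-3,3-dimethyloxiran-2-yl)ethyl]-2-methylbut-3-en-1-yl}oxy)dimethylsilane | CC(C)(C)[Si](C)(C)OC[C@@](C=C)(C)CC[C@H]1OC1(C)C | intermediate
7 | (2S)-2-[2-((2R)-3,3-dimethyloxiran-2-yl)ethyl]-2-methylbut-3-en-1-ol | OC[C@@](C=C)(C)CC[C@H]1OC1(C)C | intermediate
8 | (2S)-2-[2-((2R)-3,3-dimethyloxiran-2-yl)ethyl]-2-methylbut-3-enal | O=C[C@@](C=C)(C)CC[C@H]1OC1(C)C | intermediate
9 | 3-bromobut-3-en-1-ol | OCCC(Br)=C | starting material
10 | 3-(4,4,5,5-tetramethyl-1,3,2-dioxaborolan-2-yl)but-3-en-1-ol | OCCC(=C)B1OC(C)(C)C(C)(C)O1 | intermediate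
11 | 2-(4-iodobut-1-en-2-yl)-4,4,5,5-tetramethyl-1,3,2-dioxaborolane | ICCC(=C)B1OC(C)(C)C(C)(C)O1 | intermediate
12 | bis[3-(4,4,5,5-tetramethyl-1,3,2-dioxaborolan-2-yl)but-3-en-1-yl]zinc | C=C(CC[Zn]CCC(=C)B1OC(C)(C)C(C)(C)O1)B1OC(C)(C)C(C)(C)O1 | intermediate
13 | (3S,4R)-3-[2-((2R)-3,3-dimethyloxiran-2-yl)ethyl]-3-methyl-7-(4,4,5,5-tetramethyl-1,3,2-dioxaborolan-2-yl)octa-1,7-dien-4-ol | CC1(C)O[C@@H]1CC[C@@](C)(C=C)[C@H](O)CCC(=C)B1OC(C)(C)C(C)(C)O1 | intermediate
14 | (1R,2S)-2-[2-((2R)-3,3-dimethyloxiran-2-yl)ethyl]-2-methyl-4-(4,4,5,5-tetramethyl-1,3,2-dioxaborolan-2-yl)cyclohex-3-en-1-ol | CC1(C)O[C@@H]1CC[C@@]1(C)C=C(B2OC(C)(C)C(C)(C)O2)CC[C@H]1O | intermediate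
15 | acetylene | C#C | starting material
16 | (1E,3E)-1,4-diiodobuta-1,3-diene | I/C=C/C=C/I | intermediate
17 | (1R,1'R,2S,2'S)-4,4'-[(1E,3E)-buta-1,3-diene-1,4-diyl]bis{2-[2-((2R)-3,3-dimethyloxiran-2-yl)ethyl]-2-methylcyclohex-3-en-1-ol} | CC1(C)O[C@@H]1CC[C@@]1(C)C=C(/C=C/C=C/C2=C[C@](C)(CC[C@H]3OC3(C)C)[C@H](O)CC2)CC[C@H]1O | target

**Step count and risks**

Total step count: 12. Longest linear sequence: 9 steps (steps 1 to 7, 10 and 12).

Steps most likely to fail:

1. Step 10. What may go wrong: transfer of a residual ethyl group in place of the functionalised alkyl group, erosion of facial control at the hindered aldehyde, or deactivation of the ruthenium carbene and opening of the oxirane by the neighbouring zinc alkoxide during the metathesis stage. The fallback sets out from 8 and returns to the route at 14. It separates the two bond formations and sets C6 by ketone reduction instead of by the addition. Aldehyde 8 and dialkylzinc 12 (made from 11 as before), with 2-(dimethylamino)ethanol as an achiral promoter in toluene, would give the C4-epimeric dienols (3S,4RS)-3-[2-((2R)-3,3-dimethyloxiran-2-yl)ethyl]-3-methyl-7-(4,4,5,5-tetramethyl-1,3,2-dioxaborolan-2-yl)octa-1,7-dien-4-ol F1. Ley–Griffith oxidation (nPr4N[RuO4], N-methylmorpholine N-oxide) would give the dienone (3S)-3-[2-((2R)-3,3-dimethyloxiran-2-yl)ethyl]-3-methyl-7-(4,4,5,5-tetramethyl-1,3,2-dioxaborolan-2-yl)octa-1,7-dien-4-one F2. Ring-closing metathesis (second-generation Grubbs catalyst, CH2Cl2, 40 °C) would give (2S)-2-[2-((2R)-3,3-dimethyloxiran-2-yl)ethyl]-2-methyl-4-(4,4,5,5-tetramethyl-1,3,2-dioxaborolan-2-yl)cyclohex-3-en-1-one F3. Corey–Bakshi–Shibata reduction ((S)-Me-CBS, catecholborane, toluene, −78 °C), with the quaternary carbon as the large group, should then give the (R)-carbinol 14.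

2. Step 3. What may go wrong: hydride shift in place of siloxymethyl migration (leading to the α-siloxy ketone), or loss of stereochemical fidelity if the tertiary cation rotates before the 1,2-shift. The fallback sets out from 1 and returns to the route at 5. It builds the quaternary centre by enantioselective C–B bond formation instead of by rearrangement. Geraniol 1 with ClCO2Me and pyridine would give geranyl methyl carbonate F4. Copper-catalysed enantioselective allylic substitution with B2pin2 (Cu(OTf)2, chiral imidazolinium sulfonate ligand precursor, NaOMe, DME, −30 °C), the ligand enantiomer being chosen for the (R)-product, would give the tertiary allylic boronate 2-[(3R)-3,7-dimethylocta-1,6-dien-3-yl]-4,4,5,5-tetramethyl-1,3,2-dioxaborolane F5. Matteson homologation with LiCH2Cl (BrCH2Cl, n-BuLi, THF, −78 °C to rt) would give, with retention at the migrating carbon, 2-{[(2S)-2-ethenyl-2,6-dimethylhept-5-en-1-yl]}-4,4,5,5-tetramethyl-1,3,2-dioxaborolane F6. Oxidation (NaBO3, THF/H2O) would give (2S)-2-ethenyl-2,6-dimethylhept-5-en-1-ol F7, and silylation (TBSCl, imidazole) would give 5.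

3. Step 12. What may go wrong: protodeboronation of the cyclohexenyl boronate, stalling after the first coupling, or isomerisation and decomposition of the tetraene under aqueous base. The fallback sets out from 14 and returns to the route at 17. It reverses the polarity of the union and runs it without base as a Stille coupling. Iododeboronation of 14 through its boronate complex (aq. NaOH, I2, THF, 0 °C) would give (1R,2S)-2-[2-((2R)-3,3-dimethyloxiran-2-yl)ethyl]-4-iodo-2-methylcyclohex-3-en-1-ol F8. Diiodide 16, by iodine–lithium exchange (t-BuLi, Et2O, −78 °C) and quenching with Bu3SnCl, would give (1E,3E)-1,4-bis(tributylstannyl)buta-1,3-diene F9. Twofold Stille coupling of two molecules of the iodide with the distannane (Pd2(dba)3, AsPh3, NMP, rt, dark) should give 17.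

**Further compounds**

F1 | step 10 | (3S,4RS)-3-[2-((2R)-3,3-dimethyloxiran-2-yl)ethyl]-3-methyl-7-(4,4,5,5-tetramethyl-1,3,2-dioxaborolan-2-yl)octa-1,7-dien-4-ol | CC1(C)O[C@@H]1CC[C@@](C)(C=C)C(O)CCC(=C)B1OC(C)(C)C(C)(C)O1
F2 | step 10 | (3S)-3-[2-((2R)-3,3-dimethyloxiran-2-yl)ethyl]-3-methyl-7-(4,4,5,5-tetramethyl-1,3,2-dioxaborolan-2-yl)octa-1,7-dien-4-one | CC1(C)O[C@@H]1CC[C@@](C)(C=C)C(=O)CCC(=C)B1OC(C)(C)C(C)(C)O1
F3 | step 10 | (2S)-2-[2-((2R)-3,3-dimethyloxiran-2-yl)ethyl]-2-methyl-4-(4,4,5,5-tetramethyl-1,3,2-dioxaborolan-2-yl)cyclohex-3-en-1-one | CC1(C)O[C@@H]1CC[C@@]1(C)C=C(B2OC(C)(C)C(C)(C)O2)CCC1=O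
F4 | step 3 | geranyl methyl carbonate | COC(=O)OC/C=C(\C)CCC=C(C)C
F5 | step 3 | 2-[(3R)-3,7-dimethylocta-1,6-dien-3-yl]-4,4,5,5-tetramethyl-1,3,2-dioxaborolane | CC(C)=CCC[C@@](C)(C=C)B1OC(C)(C)C(C)(C)O1
F6 | step 3 | 2-{[(2S)-2-ethenyl-2,6-dimethylhept-5-en-1-yl]}-4,4,5,5-tetramethyl-1,3,2-dioxaborolane | CC(C)=CCC[C@@](C)(C=C)CB1OC(C)(C)C(C)(C)O1
F7 | step 3 | (2S)-2-ethenyl-2,6-dimethylhept-5-en-1-ol | CC(C)=CCC[C@@](C)(C=C)CO
F8 | step 12 | (1R,2S)-2-[2-((2R)-3,3-dimethyloxiran-2-yl)ethyl]-4-iodo-2-methylcyclohex-3-en-1-ol | CC1(C)O[C@@H]1CC[C@@]1(C)C=C(I)CC[C@H]1O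
F9 | step 12 | (1E,3E)-1,4-bis(tributylstannyl)buta-1,3-diene | CCCC[Sn](CCCC)(CCCC)/C=C/C=C/[Sn](CCCC)(CCCC)CCCC
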